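## Structural features

The target 17 is made of two 2,2-dimethyl-2H-chromenes joined through one sp3 carbon. Ring A (aromatic) is fused to ring B (O1, C2, C3, C4), ring C (aromatic) is fused to ring D, and the methine C* (bearing CH3 and H) is bonded to C3 of ring B and to C6' of ring C. Ring A carries a 6-acetyl group hydrogen-bonded to the 5-hydroxyl and a 7-methoxy group; ring C carries methoxy groups on both carbons that flank the point of attachment (C5' and C7'). C* is the only stereocentre (S) and has no stereogenic neighbour. It is benzylic and allylic at once, so cationic conditions, strong base or a metal hydride that moves the C3=C4 double bond would erase it. Both chromene double bonds are electron-rich styrenes that do not tolerate strong acid, and the aryl methyl ketone excludes hard nucleophiles and hydrides late in the route. The real difficulty is a tertiary stereocentre wedged between a di-ortho-substituted arene and a trisubstituted alkene, inside a 3-substituted 2,2-dimethylchromene that the usual phenol–enal annulation does not give directly. The key step exploits the fact that C2 of ring B carries only O1, two methyl groups and C3: it is an acetone carbon, so ring B equals the non-chelated ring-A hydroxyl, the styrene C3=C4 and acetone, with C* already in place on C3.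

## Logic of the disconnections

17 ⇒ 14 + 15. The bonds cut are O1'–C2' and C4'–C4a' of ring D. Ring D is removed first because its double bond would not survive the Lewis acid that closes ring B. The gain is one ring and five carbons, and the ring-C hydroxyl of 14 has two equivalent ortho carbons, so no regiochemical question arises. The forward step must leave the acetyl group and ring B alone; the ring-A hydroxyl of 14 has no free ortho carbon and cannot compete.

14 ⇒ 13. The acyl–oxygen bond on ring C is cut. The acyl group is there to lower the nucleophilicity of ring C during the acid step. The forward step must be a mild methanolysis that spares the ketone and C*.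

13 ⇒ 10 + 11. The bonds cut are O1–C2 and C2–C3 of ring B. C2 is the carbon of 11, and removing it takes away ring B and its quaternary centre at once, leaving an open-chain styrene whose only stereocentre is insulated from the reacting atoms. The forward step must use the hydroxyl that is not hydrogen-bonded to the acetyl group, attack through C3 and not C4, and never place a cation on C*.

10 ⇒ 7 + 9. The alkenyl–aryl bond C4–C4a is cut. This divides the molecule into halves of similar size, and an sp2–sp2 coupling neither touches C* nor leaves the alkene geometry open, since E is carried in by 7. The forward step must couple at a ring carbon flanked by two free hydroxyls.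

9 ⇒ 8. The C–I bond is cut at the ring carbon between the two hydroxyls. The forward step must be regioselective for that carbon over the one between hydroxyl and methoxyl.

7 ⇒ 5 + 6. The C3=C4 double bond is cut as a metathesis retron: C4 with its boron comes from 6, C3 from the terminal alkene of 5. This avoids metathesis with a hindered 2,6-dioxygenated ring-A styrene. The forward step must not let the double bond of 5 migrate toward C*.

5 ⇒ 3 + 4. The C*–C3 bond is cut and the methyl hydrogen is returned. Creating C* then becomes the face-selective addition of H and vinyl across an achiral styrene. The forward step needs catalyst control at a benzylic carbon flanked by two methoxy groups.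

3 ⇒ 2 ⇒ 1. The vinyl C=C goes back to the aldehyde C=O and the ester to the free hydroxyl. Both forward steps are routine, provided the ester is not attacked during olefination.

## Other disconnections considered

Alternative 1: The cut is C3–C4, with the hydrogen on C* removed at the same time, which opens ring B to the salicylaldehyde A1 carrying a (Z)-trisubstituted alkene C3=C* on its tertiary aryl ether. Forward, a chiral rhodium–bisphosphine catalyst would add the aldehyde C–H across that alkene to give chromanone A2, closing ring B and setting C* (and C3) in one operation.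
- In favour: the stereocentre is made catalytically in the ring-forming step from an achiral substrate; the hydroxyl next to the aldehyde anchors the metal and holds back decarbonylation; ring D can be carried through because no Lewis acid is used; ring C needs no protecting group. On these four points the alternative is better than the chosen plan.
- Against: insertion of a trisubstituted alkene bearing a di-ortho-methoxy aryl group into an acyl rhodium hydride is slow, so decarbonylation and alkene isomerisation (which would feed the wrong geometry into a stereospecific addition) can compete. A1 itself needs a geometrically pure Z alkene on a tertiary aryl ether. After A2, three more operations are required: reduction of the C4 ketone, dehydration toward C3, and conversion of the nitrile into the acetyl group with a methyl organometallic beside a free phenol. The C3 stereocentre is thrown away in the process.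
- Comparison: structurally both plans close ring B late. Mechanistically the alternative extends a known reaction class to an unusually hindered alkene, while the chosen plan uses an unprecedented but electronically well-matched cation–olefin closure. In step count the two are about equal; the alternative spends its steps after the key step on oxidation-state repair, the chosen plan spends them before it on fragment synthesis.

Alternative 2: The cuts are C*–C6' and C3–C4. Aldehyde A3 (ring A with a tertiary 2-methylpent-3-yn-2-yl ether) and boronic acid A4 (rings C and D) would be joined by a chiral rhodium hydroxide–bisphosphine catalyst: the aryl–rhodium adds syn across the alkyne and the alkenyl–rhodium then adds to the aldehyde, giving allylic alcohol A5. A reductive allylic transposition through an allylic diazene would then move the double bond into ring B and deliver hydrogen to C*, relaying the C4 configuration to C*.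
- In favour: it is the most convergent option, joining the two halves and closing ring B in the same step; in convergence it is better than the chosen plan. The suprafacial hydrogen delivery is stereochemically well defined.
- Against: A4 is a di-ortho-substituted, electron-rich arylboronic acid, slow to transmetalate and quick to protodeboronate. The aryl group has to be placed on an alkyne whose other end is quaternary, giving a strained tetrasubstituted exocyclic alkene. The methyl ketone competes with the aldehyde as acceptor. The transposition needs a clean displacement at a hindered benzylic–allylic carbinol on an electron-rich ring that ionises easily, so the stereochemical relay may leak. The methoxymethyl ether must finally be removed with acid beside two chromenes.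
- Comparison: the step count is equal or slightly lower and the convergence higher, but three uncertain operations follow the union of the fragments, against one in the chosen plan.

Alternative 3: The cut is the C3=C4 double bond. Enyne A6 (ring-A styrene plus an aryl alkyne on the tertiary ether) would undergo exo ring-closing enyne metathesis with a ruthenium alkylidene catalyst to the 1,3-diene A7, in which C* is an sp2 carbon bearing =CH2. A later enantioselective hydrogenation of that 1,1-disubstituted alkene would create C*.
- In favour: the ring closure is neutral and belongs to a well-established reaction class, so a silyl ether on ring C and the keto-phenol are tolerated. The connectivity of A6 fixes which oxygen is in the ring and where the C3 substituent sits. On functional-group tolerance, on regiochemical certainty and on precedent for the ring-forming step itself, this alternative is better than the chosen plan.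
- Against: the key step does not set C*. The stereocentre depends on a late hydrogenation that must select the 1,1-disubstituted alkene of a conjugated diene over the ring alkene, avoid 1,4-addition, and distinguish the faces of an alkene whose aryl group is twisted out of plane by two ortho-methoxy groups; little in the substrate steers it. A6 needs a tertiary propargylic aryl ether with a hindered internal aryl alkyne, and such ethers undergo Claisen rearrangement on heating.
- Comparison: the length is comparable. The alternative trades the uncertain ring closure of the chosen plan for an uncertain stereocentre, and an enantiomer problem at the end of a route is the more costly of the two.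

Key step: step 7

Remarks on the chemistry.
- By the sequence rule aryl > alkenyl > methyl > H at C*, so C* is S in 5, 7, 10, 12, 13, 14, 16 and 17. The open-chain styrene 10 and the ring-closed 13 were checked against 17 and carry the same arrangement at C*; their structures needed no correction.
- Assumption: the sense of induction of the nickel catalyst in step 3 follows the parent vinylarene series and must be confirmed on 5. Both ligand antipodes are accessible, so the route does not depend on this.
- On the way to 10 the pivalate never meets a Grignard reagent or a hydride, no ionisable 2,6-dimethoxycinnamyl halide is made, and no metathesis is asked of the hindered ring-A styrene.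

Step 1
Reactants: 1 4-hydroxy-2,6-dimethoxybenzaldehyde
Product: 2 4-formyl-3,5-dimethoxyphenyl 2,2-dimethylpropanoate
Conditions: PivCl (1.2 equiv), Et3N (1.5 equiv), DMAP (5 mol%), CH2Cl2, 0 °C → rt
Reagents that add atoms: pivaloyl chloride, CC(C)(C)C(Cl)=O
Why: DMAP-catalysed acylation of the only hydroxyl; the bulky ester should resist the ylide, the metathesis and the aqueous phosphate of later steps, and it lowers the electron density of ring C for step 7.

Step 2
Reactants: 2 4-formyl-3,5-dimethoxyphenyl 2,2-dimethylpropanoate
Product: 3 4-ethenyl-3,5-dimethoxyphenyl 2,2-dimethylpropanoate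
Conditions: Ph3PCH3Br (1.25 equiv), NaN(SiMe3)2 (1.15 equiv), THF, 0 °C; then 2, −78 → 0 °C
Reagents that add atoms: methyltriphenylphosphonium bromide, C[P+](c1ccccc1)(c1ccccc1)c1ccccc1.[Br-]
Why: Wittig methylenation; the aldehyde is far more electrophilic than the hindered aryl ester, and the phosphonium salt is kept in slight excess over the base so that no free amide remains to attack the ester.

Step 3
Reactants: 3 4-ethenyl-3,5-dimethoxyphenyl 2,2-dimethylpropanoate; 4 ethene
Product: 5 4-[(2S)-but-3-en-2-yl]-3,5-dimethoxyphenyl 2,2-dimethylpropanoate
Conditions: C2H4 (1 atm), [Ni(η3-C3H5)Br]2 (1 mol%), binaphthyl N,N-bis(1-phenylethyl)phosphoramidite (2 mol%, antipode giving S), Na[B(3,5-(CF3)2C6H3)4] (2.5 mol%), CH2Cl2, −70 °C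
Reagents that add atoms: none
Why: Nickel-catalysed asymmetric hydrovinylation of a vinylarene: the cationic nickel hydride adds to the styrene to give an η3-benzyl complex, ethene inserts at the benzylic carbon and β-hydride elimination releases the 3-arylbut-1-ene. C* is set by the chiral phosphoramidite on nickel, which selects the enantiotopic face of the styrene; the ligand antipode is chosen to give S.

Step 4
Reactants: 5 4-[(2S)-but-3-en-2-yl]-3,5-dimethoxyphenyl 2,2-dimethylpropanoate; 6 2-ethenyl-4,4,5,5-tetramethyl-1,3,2-dioxaborolane
Product: 7 3,5-dimethoxy-4-[(2S,3E)-4-(4,4,5,5-tetramethyl-1,3,2-dioxaborolan-2-yl)but-3-en-2-yl]phenyl 2,2-dimethylpropanoate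
Conditions: 6 (4 equiv), RuCl2(H2IMes)(=CH-C6H4-2-O-i-Pr) (second-generation Hoveyda–Grubbs catalyst, 5 mol%), 1,4-benzoquinone (10 mol%), CH2Cl2, 40 °C
Reagents that add atoms: none
Why: Olefin cross-metathesis with a vinylboronate; the E isomer is favoured thermodynamically, the excess of 6 should outrun homodimerisation of the hindered alkene, and benzoquinone should suppress ruthenium hydride migration of the double bond toward C*.

Step 5
Reactants: 8 1-(2,4-dihydroxy-6-methoxyphenyl)ethanone
Product: 9 1-(2,4-dihydroxy-3-iodo-6-methoxyphenyl)ethanone
Conditions: NIS (1.0 equiv), MeCN, −10 → 0 °C, dark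
Reagents that add atoms: N-iodosuccinimide, O=C1CCC(=O)N1I
Why: Electrophilic aromatic iodination; the carbon between the two hydroxyls, ortho to the chelated hydroxyl, is expected to be the most nucleophilic site, as in halogenation of related 2-hydroxy-4,6-dioxygenated acetophenones. One equivalent at low temperature should limit di-iodination.

Step 6
Reactants: 7 3,5-dimethoxy-4-[(2S,3E)-4-(4,4,5,5-tetramethyl-1,3,2-dioxaborolan-2-yl)but-3-en-2-yl]phenyl 2,2-dimethylpropanoate; 9 1-(2,4-dihydroxy-3-iodo-6-methoxyphenyl)ethanone
Product: 10 4-[(2S,3E)-4-(3-acetyl-2,6-dihydroxy-4-methoxyphenyl)but-3-en-2-yl]-3,5-dimethoxyphenyl 2,2-dimethylpropanoate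
Conditions: Pd(dppf)Cl2 (5 mol%), K3PO4 (3.5 equiv), 1,4-dioxane/H2O (5:1), degassed, 60 °C; then aq. NH4Cl
Reagents that add atoms: none
Why: Suzuki–Miyaura coupling: zerovalent palladium inserts into the C–I bond and the alkenyl group is transferred from boron with retention of the E geometry, so C* is not involved. Aqueous phosphate should keep the two hydroxyls as phenoxides without cleaving the hindered ester.

Step 7
Reactants: 10 4-[(2S,3E)-4-(3-acetyl-2,6-dihydroxy-4-methoxyphenyl)but-3-en-2-yl]-3,5-dimethoxyphenyl 2,2-dimethylpropanoate; 11 2,2-dimethoxypropane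
Product: 13 4-[(1S)-1-(6-acetyl-5-hydroxy-7-methoxy-2,2-dimethyl-2H-chromen-3-yl)ethyl]-3,5-dimethoxyphenyl 2,2-dimethylpropanoate, via mixed methyl ketal 12 (not isolated)
Conditions: 11 (8 equiv), BF3·OEt2 (0.3 equiv), 4 Å MS, CH2Cl2, −40 → 0 °C; then Et3N
Reagents that add atoms: none
Why: Proposed new method: BF3 should exchange the hydroxyl of 10 that is not hydrogen-bonded to the acetyl group with 11 to give the mixed ketal 12, which loses methanol to an aryloxy oxocarbenium ion; the styrene then attacks the cationic C2 through C3, its nucleophilic terminus, giving a C4 benzylic cation stabilised by the three ring-A oxygens, and loss of the C3 proton gives the 2H-chromene; the closest known reaction type is the Prins cyclisation of homoallylic alcohols with acetals (its arene counterpart being the oxa-Pictet–Spengler reaction). Ring B closes in the 6-endo mode with respect to the alkene. If the C2–C3 bond formed first (attack of C3 on the methoxy oxocarbenium ion of 11, then ionisation of the tertiary allylic ether and capture by oxygen), the same product would result, the second half being the known acid cyclisation of ortho-hydroxycinnamyl tertiary carbinols to 2,2-dimethylchromenes. No stereocentre is created, and C* should keep its configuration because neither cation is centred on it and the proton lost comes from C3. Site selectivity between the two hydroxyls is needed: the one next to the acetyl group is tied up in the hydrogen bond, and closure through it would sacrifice that chelate, so both rate and equilibrium should favour the other oxygen as O1. Regioselectivity within the alkene is needed: the ring-A oxygens polarise the styrene so that C3, not C4, is the nucleophilic carbon. Chemoselectivity against ring C and against the product is needed: the pivalate lowers the nucleophilicity of ring C, the product alkene is hindered at C3 so a second addition is unlikely, the sieves take up methanol, and the acid is kept substoichiometric so that boron does not settle on the keto-phenol.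

Step 8
Reactants: 13 4-[(1S)-1-(6-acetyl-5-hydroxy-7-methoxy-2,2-dimethyl-2H-chromen-3-yl)ethyl]-3,5-dimethoxyphenyl 2,2-dimethylpropanoate
Product: 14 1-{5-hydroxy-3-[(1S)-1-(4-hydroxy-2,6-dimethoxyphenyl)ethyl]-7-methoxy-2,2-dimethyl-2H-chromen-6-yl}ethanone
Conditions: K2CO3 (0.3 equiv), MeOH/THF (3:1), rt
Reagents that add atoms: none
Why: Base-catalysed methanolysis (transesterification) of the aryl ester, phenoxide being a good leaving group; the ketone and both alkenes are inert, and the C*–H is not acidic enough to be touched by carbonate.

Step 9
Reactants: 14 1-{5-hydroxy-3-[(1S)-1-(4-hydroxy-2,6-dimethoxyphenyl)ethyl]-7-methoxy-2,2-dimethyl-2H-chromen-6-yl}ethanone; 15 3-methylbut-2-enal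
Product: 17 1-{3-[(1S)-1-(5,7-dimethoxy-2,2-dimethyl-2H-chromen-6-yl)ethyl]-5-hydroxy-7-methoxy-2,2-dimethyl-2H-chromen-6-yl}ethanone, via ortho-quinone methide 16 (not isolated)
Conditions: 15 (3 equiv), ethylenediammonium diacetate (20 mol%), xylene, 130 °C
Reagents that add atoms: none
Why: Amine salt-catalysed Knoevenagel-type condensation followed by oxa-6π electrocyclisation: the iminium ion of 15 is attacked by a carbon ortho to the free ring-C hydroxyl, loss of the amine gives the ortho-quinone methide 16, and this closes to ring D. The two ortho carbons are equivalent, the ring-A hydroxyl has no free ortho carbon, and no stereocentre is formed.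

## Compound list

1 | 4-hydroxy-2,6-dimethoxybenzaldehyde | COc1cc(O)cc(OC)c1C=O | starting material
2 | 4-formyl-3,5-dimethoxyphenyl 2,2-dimethylpropanoate | COc1cc(OC(=O)C(C)(C)C)cc(OC)c1C=O | intermediate
3 | 4-ethenyl-3,5-dimethoxyphenyl 2,2-dimethylpropanoate | COc1cc(OC(=O)C(C)(C)C)cc(OC)c1C=C | intermediate
4 | ethene | C=C | starting material
5 | 4-[(2S)-but-3-en-2-yl]-3,5-dimethoxyphenyl 2,2-dimethylpropanoate | C=C[C@H](C)c1c(OC)cc(OC(=O)C(C)(C)C)cc1OC | intermediate
6 | 2-ethenyl-4,4,5,5-tetramethyl-1,3,2-dioxaborolane | C=CB1OC(C)(C)C(C)(C)O1 | starting material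
7 | 3,5-dimethoxy-4-[(2S,3E)-4-(4,4,5,5-tetramethyl-1,3,2-dioxaborolan-2-yl)but-3-en-2-yl]phenyl 2,2-dimethylpropanoate | CC1(C)OB(/C=C/[C@H](C)c2c(OC)cc(OC(=O)C(C)(C)C)cc2OC)OC1(C)C | intermediate
8 | 1-(2,4-dihydroxy-6-methoxyphenyl)ethanone | CC(=O)c1c(O)cc(O)cc1OC | starting material
9 | 1-(2,4-dihydroxy-3-iodo-6-methoxyphenyl)ethanone | CC(=O)c1c(O)c(I)c(O)cc1OC | intermediate
10 | 4-[(2S,3E)-4-(3-acetyl-2,6-dihydroxy-4-methoxyphenyl)but-3-en-2-yl]-3,5-dimethoxyphenyl 2,2-dimethylpropanoate | COc1cc(O)c(/C=C/[C@H](C)c2c(OC)cc(OC(=O)C(C)(C)C)cc2OC)c(O)c1C(C)=O | intermediate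
11 | 2,2-dimethoxypropane | COC(C)(C)OC | starting material
12 | 4-[(2S,3E)-4-{3-acetyl-2-hydroxy-4-methoxy-6-[(2-methoxypropan-2-yl)oxy]phenyl}but-3-en-2-yl]-3,5-dimethoxyphenyl 2,2-dimethylpropanoate (mixed methyl ketal, not isolated) | COc1cc(OC(C)(C)OC)c(/C=C/[C@H](C)c2c(OC)cc(OC(=O)C(C)(C)C)cc2OC)c(O)c1C(C)=O | intermediate
13 | 4-[(1S)-1-(6-acetyl-5-hydroxy-7-methoxy-2,2-dimethyl-2H-chromen-3-yl)ethyl]-3,5-dimethoxyphenyl 2,2-dimethylpropanoate | COc1cc2c(c(O)c1C(C)=O)C=C([C@H](C)c1c(OC)cc(OC(=O)C(C)(C)C)cc1OC)C(C)(C)O2 | intermediate
14 | 1-{5-hydroxy-3-[(1S)-1-(4-hydroxy-2,6-dimethoxyphenyl)ethyl]-7-methoxy-2,2-dimethyl-2H-chromen-6-yl}ethanone | COc1cc2c(c(O)c1C(C)=O)C=C([C@H](C)c1c(OC)cc(O)cc1OC)C(C)(C)O2 | intermediate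
15 | 3-methylbut-2-enal | CC(C)=CC=O | starting material
16 | 4-[(1S)-1-(6-acetyl-5-hydroxy-7-methoxy-2,2-dimethyl-2H-chromen-3-yl)ethyl]-3,5-dimethoxy-6-(3-methylbut-2-en-1-ylidene)cyclohexa-2,4-dien-1-one (ortho-quinone methide, not isolated) | CC(C)=CC=C1C(=O)C=C(OC)C([C@@H](C)C2=Cc3c(O)c(C(C)=O)c(OC)cc3OC2(C)C)=C1OC | intermediate
17 | 1-{3-[(1S)-1-(5,7-dimethoxy-2,2-dimethyl-2H-chromen-6-yl)ethyl]-5-hydroxy-7-methoxy-2,2-dimethyl-2H-chromen-6-yl}ethanone | COc1cc2c(c(O)c1C(C)=O)C=C([C@H](C)c1c(OC)cc3c(c1OC)C=CC(C)(C)O3)C(C)(C)O2 | target

## Step count and least certain steps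

Total: 9 steps. Longest linear sequence: 8 steps (steps 1, 2, 3, 4, 6, 7, 8 and 9, from 1 to 17); step 5 is a one-step branch.

Step 7 (key step, beyond known chemistry). Several processes could defeat it:
- The mixed ketal could ionise mainly by loss of the phenol and not of methanol, so that the reaction idles at reversible ketal exchange.
- Cationic oligomerisation of the electron-rich styrene, or Friedel–Crafts capture of an oxocarbenium ion by ring C, could outrun the closure.
- Boron could bind the keto-phenol and withdraw the catalyst.
- Closure through the chelated hydroxyl would give the regioisomeric ring.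

The fallback uses known chemistry only, sets out from 7 and 8 and comes back at 13:
- Oxidation of the alkenylboronate 7 (NaBO3·4H2O, THF/H2O, rt) would give the aldehyde 3,5-dimethoxy-4-[(2S)-4-oxobutan-2-yl]phenyl 2,2-dimethylpropanoate F1.
- Silylation (Me3SiCl, Et3N, NaI, MeCN) would give its trimethylsilyl enol ether 3,5-dimethoxy-4-[(2S)-4-(trimethylsilyloxy)but-3-en-2-yl]phenyl 2,2-dimethylpropanoate F2.
- Mukaiyama aldol-type addition of F2 to 11 (Me3SiOTf cat., CH2Cl2, −78 °C) would give the β-methoxy aldehyde 4-[(2S)-3-formyl-4-methoxy-4-methylpentan-2-yl]-3,5-dimethoxyphenyl 2,2-dimethylpropanoate F3.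
- Elimination of methanol with DBU would give the α-branched enal 4-[(2R)-3-formyl-4-methylpent-3-en-2-yl]-3,5-dimethoxyphenyl 2,2-dimethylpropanoate F4. The descriptor changes by the sequence rule only; the arrangement at C* is that of 7.
- Condensation of F4 with 8 (ethylenediammonium diacetate, xylene, reflux) is the classical Knoevenagel/oxa-6π chromene annulation of an acylphloroglucinol-type phenol. It attacks the carbon between the hydroxyls, closes on the non-chelated oxygen and would form ring B of 13 directly. The price is an annulation with a hindered α-branched enal.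

Step 3. Turnover or enantioselection could be poor, because the two ortho-methoxy groups crowd, and may chelate, the cationic nickel hydride and its η3-benzyl intermediate. Isomerisation of the product alkene into conjugation with the arene by the same hydride would destroy C*. The fallback forms the C*–CH3 bond instead of the C*–vinyl bond; it sets out from 2 and comes back at 5:
- Addition of CH2=CHMgBr (THF, −78 °C) would give racemic 4-(1-hydroxyprop-2-en-1-yl)-3,5-dimethoxyphenyl 2,2-dimethylpropanoate F5.
- PBr3 (Et2O, 0 °C) would give, with allylic transposition, 4-[(1E)-3-bromoprop-1-en-1-yl]-3,5-dimethoxyphenyl 2,2-dimethylpropanoate F6, to be used at once.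
- Copper-catalysed asymmetric SN2' methylation (MeMgBr, CuBr·SMe2 5 mol%, Taniaphos 6 mol%, antipode giving S, CH2Cl2, −75 °C) would deliver 5.

Step 4. Productive metathesis at the hindered, allylically branched alkene may be slow, leaving time for ruthenium hydride-mediated double-bond migration that erodes C*. The fallback replaces metathesis by cleavage and olefination; it sets out from 5 and comes back at 7:
- Lemieux–Johnson cleavage (OsO4 2 mol%, NaIO4, 2,6-lutidine, dioxane/H2O) would give 3,5-dimethoxy-4-[(2R)-1-oxopropan-2-yl]phenyl 2,2-dimethylpropanoate F7 (same arrangement at C*), to be used without storage.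
- Takai-type olefination with 2-(dichloromethyl)-4,4,5,5-tetramethyl-1,3,2-dioxaborolane (CrCl2, LiI, THF, rt), a non-basic and E-selective reaction, would give 7.

Step 6. Protodeiodination and slow oxidative addition at the electron-rich bis-phenoxide are possible, as is acyl transfer from the pivalate to a phenoxide at 60 °C. The fallback couples a non-ionisable partner and unmasks afterwards; it sets out from 9 and comes back at 10:
- Etherification (NaH, MOMCl, DMF, 0 °C → rt) would give 1-[3-iodo-6-methoxy-2,4-bis(methoxymethoxy)phenyl]ethanone F8.
- Suzuki–Miyaura coupling of F8 with 7 (Pd(dppf)Cl2, K3PO4, dioxane/H2O, 70 °C) would give 4-{(2S,3E)-4-[3-acetyl-4-methoxy-2,6-bis(methoxymethoxy)phenyl]but-3-en-2-yl}-3,5-dimethoxyphenyl 2,2-dimethylpropanoate F9.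
- Acid methanolysis of the two acetals (HCl, MeOH/THF, 40 °C) would give 10; the aryl ester is stable to these conditions.

Step 9. The monohydric ring-C phenol may be too slow toward the iminium ion at a practical temperature, and aldol condensation of 15 at the acetyl methyl group could then take over. The fallback builds ring D by rearrangement instead of condensation; it sets out from 14 and comes back at 17:
- Selective O-alkylation of the non-chelated ring-C hydroxyl with 3-chloro-3-methylbut-1-yne (K2CO3, KI, CuI cat., acetone, reflux) would give 1-{5-hydroxy-3-[(1S)-1-{2,6-dimethoxy-4-[(2-methylbut-3-yn-2-yl)oxy]phenyl}ethyl]-7-methoxy-2,2-dimethyl-2H-chromen-6-yl}ethanone F10.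
- Heating (xylene, 140 °C) would trigger the aryl propargyl ether Claisen rearrangement, hydrogen shift and oxa-6π closure to 17.

## Further compounds

F1 | step 7 | 3,5-dimethoxy-4-[(2S)-4-oxobutan-2-yl]phenyl 2,2-dimethylpropanoate | O=CC[C@H](C)c1c(OC)cc(OC(=O)C(C)(C)C)cc1OC
F2 | step 7 | 3,5-dimethoxy-4-[(2S)-4-(trimethylsilyloxy)but-3-en-2-yl]phenyl 2,2-dimethylpropanoate (E/Z mixture) | C[Si](C)(C)OC=C[C@H](C)c1c(OC)cc(OC(=O)C(C)(C)C)cc1OC
F3 | step 7 | 4-[(2S)-3-formyl-4-methoxy-4-methylpentan-2-yl]-3,5-dimethoxyphenyl 2,2-dimethylpropanoate (mixture at C3 of the chain) | COC(C)(C)C(C=O)[C@H](C)c1c(OC)cc(OC(=O)C(C)(C)C)cc1OC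
F4 | step 7 | 4-[(2R)-3-formyl-4-methylpent-3-en-2-yl]-3,5-dimethoxyphenyl 2,2-dimethylpropanoate (arrangement at C* as in 7) | CC(C)=C(C=O)[C@H](C)c1c(OC)cc(OC(=O)C(C)(C)C)cc1OC
F5 | step 3 | 4-(1-hydroxyprop-2-en-1-yl)-3,5-dimethoxyphenyl 2,2-dimethylpropanoate (racemic) | C=CC(O)c1c(OC)cc(OC(=O)C(C)(C)C)cc1OC
F6 | step 3 | 4-[(1E)-3-bromoprop-1-en-1-yl]-3,5-dimethoxyphenyl 2,2-dimethylpropanoate | BrC/C=C/c1c(OC)cc(OC(=O)C(C)(C)C)cc1OC
F7 | step 4 | 3,5-dimethoxy-4-[(2R)-1-oxopropan-2-yl]phenyl 2,2-dimethylpropanoate (arrangement at C* as in 5) | O=C[C@H](C)c1c(OC)cc(OC(=O)C(C)(C)C)cc1OC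
F8 | step 6 | 1-[3-iodo-6-methoxy-2,4-bis(methoxymethoxy)phenyl]ethanone | CC(=O)c1c(OCOC)c(I)c(OCOC)cc1OC
F9 | step 6 | 4-{(2S,3E)-4-[3-acetyl-4-methoxy-2,6-bis(methoxymethoxy)phenyl]but-3-en-2-yl}-3,5-dimethoxyphenyl 2,2-dimethylpropanoate | COCOc1cc(OC)c(C(C)=O)c(OCOC)c1/C=C/[C@H](C)c1c(OC)cc(OC(=O)C(C)(C)C)cc1OC
F10 | step 9 | 1-{5-hydroxy-3-[(1S)-1-{2,6-dimethoxy-4-[(2-methylbut-3-yn-2-yl)oxy]phenyl}ethyl]-7-methoxy-2,2-dimethyl-2H-chromen-6-yl}ethanone | C#CC(C)(C)Oc1cc(OC)c([C@@H](C)C2=Cc3c(O)c(C(C)=O)c(OC)cc3OC2(C)C)c(OC)c1
A1 | alternative 1 | 4-{[(3Z)-4-(5,7-dimethoxy-2,2-dimethyl-2H-chromen-6-yl)-2-methylpent-3-en-2-yl]oxy}-3-formyl-2-hydroxy-6-methoxybenzonitrile | N#Cc1c(OC)cc(OC(C)(C)/C=C(/C)c2c(OC)cc3c(c2OC)C=CC(C)(C)O3)c(C=O)c1O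
A2 | alternative 1 | 3-[1-(5,7-dimethoxy-2,2-dimethyl-2H-chromen-6-yl)ethyl]-5-hydroxy-7-methoxy-2,2-dimethyl-4-oxochroman-6-carbonitrile (single diastereomer) | CC1(C)Oc2cc(OC)c(C#N)c(O)c2C(=O)[C@H]1[C@H](C)c1c(OC)cc2c(c1OC)C=CC(C)(C)O2
A3 | alternative 2 | 3-acetyl-4-methoxy-2-(methoxymethoxy)-6-[(2-methylpent-3-yn-2-yl)oxy]benzaldehyde | CC#CC(C)(C)Oc1cc(OC)c(C(C)=O)c(OCOC)c1C=O
A4 | alternative 2 | (5,7-dimethoxy-2,2-dimethyl-2H-chromen-6-yl)boronic acid | OB(O)c1c(OC)cc2c(c1OC)C=CC(C)(C)O2
A5 | alternative 2 | 6-acetyl-3-[1-(5,7-dimethoxy-2,2-dimethyl-2H-chromen-6-yl)ethylidene]-7-methoxy-5-(methoxymethoxy)-2,2-dimethylchroman-4-ol (aryl cis to C4, single enantiomer) | CC1(C)Oc2cc(OC)c(C(C)=O)c(OCOC)c2[C@@H](O)/C1=C(/C)c1c(OC)cc2c(c1OC)C=CC(C)(C)O2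
A6 | alternative 3 | 1-{4-[(4-{4-[tert-butyl(dimethyl)silyloxy]-2,6-dimethoxyphenyl}-2-methylbut-3-yn-2-yl)oxy]-3-ethenyl-2-hydroxy-6-methoxyphenyl}ethanone | C=Cc1c(O)c(C(C)=O)c(OC)cc1OC(C)(C)C#Cc1c(OC)cc(O[Si](C)(C)C(C)(C)C)cc1OC
A7 | alternative 3 | 1-{3-[1-{4-[tert-butyl(dimethyl)silyloxy]-2,6-dimethoxyphenyl}ethenyl]-5-hydroxy-7-methoxy-2,2-dimethyl-2H-chromen-6-yl}ethanone | COc1cc2c(c(O)c1C(C)=O)C=C(C(=C)c1c(OC)cc(O[Si](C)(C)C(C)(C)C)cc1OC)C(C)(C)O2
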